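**Retrosynthetic overview**
- The strategy rests on one feature: ring B (C5–C10) with its C8 methyl, the C7=C8 alkene and the C5 stereocentre is the ring of (S)-carvone, and the isopropenyl carbon of carvone is C4, which needs only one hydrogen atom and the C3–C4 bond to become the gem-dimethyl carbon of ring A.
- Ring B comes from the chiral pool; ring A is closed second, by hydrogen-atom-transfer radical cyclisation of a 6-acryloyl-6-methylcarvone (C3–C4 bond) to a trans-fused 1,9-dione.
- The C1 ketone is deleted through its enol triflate and the C2 oxygen is put in by hydroboration of the C1=C2 alkene; the C9 ketone becomes a methylene group whose hydroboration sets H9, and a B-alkyl Suzuki coupling forms C11–C12.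
- C13 is set by Sharpless epoxidation of the C12=C13 allylic alcohol, hydride opening at C12 and one-carbon homologation of the 13,14-epoxide to the vinyl carbinol; the C2 senecioate is made last.

Key step: step 4

Remark: labdane numbering is used for all bicyclic compounds, and "syn" and "anti" give the face relative to the C10 methyl group (H5 is anti in every decalin). Compound 4 is carried as its two C6 epimers and 7 as its two carbinol epimers, since both centres are erased in steps 2 and 3.

Step 1
Reactants: 1 (S)-carvone; 2 iodomethane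
Product: 4 (5S)-2,6-dimethyl-5-(prop-1-en-2-yl)cyclohex-2-en-1-one (6-methylcarvone; methyl trans to isopropenyl in the major epimer), via lithium enolate 3 (not isolated)
Conditions: LiN(iPr)2, THF, −78 °C; then MeI, −78 → −20 °C
Reagents that add atoms: iodomethane (2), CI
Why: Kinetic deprotonation of the ring CH2 next to the ketone gives the cross-conjugated enolate, which is C-methylated (enolate alkylation); the configuration of the new centre is immaterial because it is planarised again in step 2.

Step 2
Reactants: 4 6-methylcarvone; 5 acrolein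
Product: 7 (5R)-6-(1-hydroxyprop-2-en-1-yl)-2,6-dimethyl-5-(prop-1-en-2-yl)cyclohex-2-en-1-one (hydroxyallyl arm trans to isopropenyl; both carbinol epimers), via lithium enolate 6 (not isolated)
Conditions: LiN(iPr)2, THF, −78 °C; then acrolein, −78 °C; AcOH quench at −78 °C
Reagents that add atoms: acrolein (5), C=CC=O
Why: The tetrasubstituted lithium enolate should undergo a kinetic aldol 1,2-addition to acrolein on the ring face opposite the neighbouring isopropenyl group, which fixes the quaternary carbon (later C10) with its methyl cis and its three-carbon arm trans to isopropenyl.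

Step 3
Reactants: 7 aldol adduct
Product: 8 2,6-dimethyl-6-(prop-2-enoyl)-5-(prop-1-en-2-yl)cyclohex-2-en-1-one (6-acryloyl-6-methylcarvone; acryloyl trans to isopropenyl)
Conditions: Dess–Martin periodinane, CH2Cl2, 0 °C → rt
Reagents that add atoms: none
Why: Dess–Martin oxidation of the secondary allylic alcohol gives the vinyl ketone under neutral conditions, and both carbinol epimers converge on one non-enolisable 1,3-diketone.

Step 4
Reactants: 8 6-acryloyl-6-methylcarvone
Product: 9 trans-fused 4,4,8,10-tetramethyldecal-7-ene-1,9-dione (2,5,5,8a-tetramethyl-4,4a,5,6,7,8a-hexahydronaphthalene-1,8-dione; H5 anti to the C10 methyl)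
Conditions: Fe(acac)3 (0.3 equiv), PhSiH3 (2.5 equiv), EtOH/(CH2OH)2, 0.02 M, 60 °C
Reagents that add atoms: none
Why: Fe(acac)3 and PhSiH3 in ethanol should form an iron hydride (trivalent iron) that transfers a hydrogen atom to the CH2 terminus of the electron-rich isopropenyl group to give the tertiary C4 radical, which adds to the β-carbon C3 of the acryloyl group (6-endo-trig closure of ring A through the new C3–C4 bond), after which the C2 α-keto radical is reduced to the enolate and protonated by the solvent. The closest known reaction type is the iron-mediated hydrogen-atom-transfer reductive coupling of an unactivated alkene with an enone (a radical conjugate addition of Giese type), used here in its intramolecular form. No stereocentre is created, since C4 becomes the gem-dimethyl carbon and C2 a CH2 group, and the trans ring fusion is dictated by C5 and C10, whose reacting arms are trans on ring B and can bridge only diequatorially. The step needs hydrogen-atom transfer to the isopropenyl group and not to either enone, and attack at C3 and not at C2; both follow from polarity matching, because the metal hydride prefers the electron-rich 1,1-disubstituted alkene and the nucleophilic tertiary radical prefers the unsubstituted β-carbon, whereas 5-exo attack at C2 would leave an unstabilised primary radical.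

Step 5
Reactants: 9 decalin-1,9-dione
Product: 11 4,4,8,10-tetramethyl-9-oxodecala-1,7-dien-1-yl trifluoromethanesulfonate (C1 enol triflate), via potassium enolate 10 (not isolated)
Conditions: KN(SiMe3)2, THF, −78 °C; then PhNTf2, −78 → 0 °C
Reagents that add atoms: N-phenylbis(trifluoromethanesulfonimide), O=S(=O)(N(c1ccccc1)S(=O)(=O)C(F)(F)F)C(F)(F)F
Why: Enol triflate formation should be selective because the C1 ketone can enolise only toward C2 (C10 is quaternary) and its α-protons are removed kinetically faster than the γ-protons of the C9 enone.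

Step 6
Reactants: 11 C1 enol triflate
Product: 12 trans-fused 4,4,8,10-tetramethyldecala-1,7-dien-9-one
Conditions: Pd(OAc)2 (cat.), PPh3, HCO2H, Bu3N, DMF, 60 °C
Reagents that add atoms: none
Why: Palladium-catalysed formate reduction of an enol triflate (oxidative addition, formate exchange, loss of CO2, C–H reductive elimination) removes the C1 oxygen and leaves the C1=C2 alkene, which cannot move into conjugation because C10 is quaternary.

Step 7
Reactants: 12 dienone; 13 dimethyltitanocene Cp2TiMe2
Product: 14 ent-drima-1,7,9(11)-triene (9-methylene-4,4,8,10-tetramethyldecala-1,7-diene)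
Conditions: Cp2TiMe2 (3 equiv), toluene, 75 °C, dark
Reagents that add atoms: dimethyltitanocene (13), C[Ti](C)(C1C=CC=C1)C1C=CC=C1
Why: Petasis methylenation through Cp2Ti=CH2 and an oxatitanacyclobutane is non-basic and small enough for the hindered, γ-enolisable C9 ketone, and gives a diene that is locked s-trans.

Step 8
Reactants: 15 prop-2-yn-1-ol; 16 trimethylaluminium
Product: 18 (E)-3-iodo-2-methylprop-2-en-1-ol, via alkenylalane 17 (not isolated)
Conditions: Me3Al (3 equiv), Cp2ZrCl2 (0.25 equiv), CH2Cl2, 0 °C → rt; then I2, THF, −30 → 0 °C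
Reagents that add atoms: trimethylaluminium (16), C[Al](C)C; iodine, II
Why: Zirconium-catalysed Negishi carboalumination adds methyl and aluminium syn across the alkyne with aluminium on the terminal carbon, and iodinolysis with retention gives the E-iodide.

Step 9
Reactants: 14 triene; 18 (E)-3-iodo-2-methylprop-2-en-1-ol
Product: 20 (12E)-15-nor-ent-labda-1,7,12-trien-14-ol (C11 syn and H9 anti to the C10 methyl), via alkylborane 19 (not isolated)
Conditions: 9-BBN (1.2 equiv), THF, 0 °C → rt; then 18, Pd(dppf)Cl2 (cat.), AsPh3, Cs2CO3, DMF/H2O, rt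
Reagents that add atoms: (E)-3-iodo-2-methylprop-2-en-1-ol (18), OC/C(C)=C/I
Why: 9-BBN should hydroborate only the exocyclic CH2 terminus of the diene at room temperature, from the face opposite the adjacent C10 methyl so that H9 ends anti and C11 syn to it, and the primary alkylborane then undergoes B-alkyl Suzuki–Miyaura coupling with retention of the E geometry.

Step 10
Reactants: 20 trienol
Product: 22 (12E)-15-nor-ent-labda-7,12-diene-2,14-diol (2-OH equatorial, anti to the C10 methyl), via catecholboronate 21 (not isolated)
Conditions: catecholborane (3 equiv), Rh(PPh3)3Cl (cat.), THF, 0 °C → rt; then NaOH, H2O2, 0 °C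
Reagents that add atoms: hydrogen peroxide, OO
Why: Rhodium-catalysed hydroboration reacts with cis-disubstituted alkenes but not with the two trisubstituted ones, should place boron on C2 (the only ring A position not next to a quaternary carbon) by cis addition from the face opposite the syn-axial C4 and C10 methyls, and the oxidation proceeds with retention to the equatorial 2-ol.

Step 11
Reactants: 22 diene-diol
Product: 23 (12R,13R)-12,13-epoxy-15-nor-ent-labd-7-ene-2,14-diol
Conditions: Ti(OiPr)4 (0.2 equiv), D-(−)-diethyl tartrate (0.25 equiv), t-BuOOH, 4 Å sieves, CH2Cl2, −20 °C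
Reagents that add atoms: tert-butyl hydroperoxide, CC(C)(C)OO
Why: Sharpless asymmetric epoxidation is reagent-controlled, so the D-(−)-tartrate should deliver oxygen to the face of the E-2-methyl allylic alcohol that gives the (12R,13R)-epoxide, and the isolated C7=C8 alkene is not touched.

Step 12
Reactants: 23 epoxy diol
Product: 24 (13S)-15-nor-ent-labd-7-ene-2,13,14-triol
Conditions: LiAlH4, THF, 0 °C → rt
Reagents that add atoms: none
Why: Hydride opening of a 2-methyl-2,3-epoxy alcohol occurs by SN2 attack at the less substituted epoxide carbon C12, so the C13–O bond is untouched and the tertiary carbinol keeps the configuration set in step 11.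

Step 13
Reactants: 24 triol
Product: 26 (13S)-13,14-epoxy-15-nor-ent-labd-7-en-2-ol, via primary tosylate 25 (not isolated)
Conditions: TsCl, Et3N, Bu2SnO (cat.), CH2Cl2, 0 °C; then K2CO3, MeOH, rt
Reagents that add atoms: none
Why: Tin-oxide-catalysed sulfonylation selects the primary hydroxyl of the 1,2-diol through its stannylene acetal, and intramolecular Williamson displacement by the tertiary alkoxide closes the epoxide without touching C13.

Step 14
Reactants: 26 terminal epoxide; 27 trimethylsulfonium iodide
Product: 28 (13S)-ent-labda-7,14-diene-2,13-diol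
Conditions: Me3S+ I− (6 equiv), n-BuLi (6 equiv), THF, −10 °C → rt
Reagents that add atoms: trimethylsulfonium iodide (27), C[S+](C)C.[I-]
Why: In the sulfonium-ylide homologation of an epoxide to an allylic alcohol, dimethylsulfonium methylide opens the epoxide at its CH2 carbon and the γ-oxido sulfonium salt loses dimethyl sulfide through its own ylide to form the vinyl group, leaving C13 unchanged.

Step 15
Reactants: 28 diene-diol; 29 3-methylbut-2-enoic acid
Product: 30 CNP0252389.1, (13S)-13-hydroxy-ent-labda-7,14-dien-2-yl 3-methylbut-2-enoate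
Conditions: DCC, DMAP (cat.), CH2Cl2, 0 °C → rt
Reagents that add atoms: 3-methylbut-2-enoic acid (29), CC(C)=CC(=O)O
Why: Steglich esterification acylates the secondary equatorial C2 hydroxyl, while the tertiary allylic C13 hydroxyl is too hindered to react.

**Compound list**
1 | (S)-carvone, (5S)-2-methyl-5-(prop-1-en-2-yl)cyclohex-2-en-1-one | CC1=CC[C@@H](CC1=O)C(C)=C | starting material
2 | iodomethane | CI | starting material
3 | lithium enolate of 1 | [Li+].CC1=CC[C@@H](C=C1[O-])C(C)=C | intermediate (not isolated)
4 | 6-methylcarvone, major epimer with methyl trans to isopropenyl | C[C@H]1C(=O)C(C)=CC[C@@H]1C(C)=C | intermediate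
5 | acrolein | C=CC=O | starting material
6 | lithium enolate of 4 | [Li+].CC1=CC[C@@H](C(C)=C1[O-])C(C)=C | intermediate (not isolated)
7 | 6-(1-hydroxyprop-2-en-1-yl)-6-methylcarvone, arm trans to isopropenyl, carbinol epimers | C=CC(O)[C@@]1(C)C(=O)C(C)=CC[C@@H]1C(C)=C | intermediate
8 | 6-acryloyl-6-methylcarvone, acryloyl trans to isopropenyl | C=CC(=O)[C@@]1(C)C(=O)C(C)=CC[C@@H]1C(C)=C | intermediate
9 | trans-fused 4,4,8,10-tetramethyldecal-7-ene-1,9-dione | CC1=CC[C@@H]2C(C)(C)CCC(=O)[C@@]2(C)C1=O | intermediate
10 | potassium C1 enolate of 9 | [K+].CC1=CC[C@@H]2C(C)(C)CC=C([O-])[C@@]2(C)C1=O | intermediate (not isolated)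
11 | C1 enol triflate of 9 | CC1=CC[C@@H]2C(C)(C)CC=C(OS(=O)(=O)C(F)(F)F)[C@@]2(C)C1=O | intermediate
12 | trans-fused 4,4,8,10-tetramethyldecala-1,7-dien-9-one | CC1=CC[C@@H]2C(C)(C)CC=C[C@@]2(C)C1=O | intermediate
13 | dimethyltitanocene (cyclopentadienyl rings drawn σ-bonded) | C[Ti](C)(C1C=CC=C1)C1C=CC=C1 | starting material
14 | ent-drima-1,7,9(11)-triene | CC1=CC[C@@H]2C(C)(C)CC=C[C@@]2(C)C1=C | intermediate
15 | prop-2-yn-1-ol | C#CCO | starting material
16 | trimethylaluminium | C[Al](C)C | starting material
17 | (E)-alkenylalane, dimethylaluminium alkoxide | C[Al](C)/C=C(\C)CO[Al](C)C | intermediate (not isolated)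
18 | (E)-3-iodo-2-methylprop-2-en-1-ol | OC/C(C)=C/I | intermediate
19 | B-(ent-drima-1,7-dien-11-yl)-9-BBN, C11 syn to the C10 methyl | CC1=CC[C@@H]2C(C)(C)CC=C[C@@]2(C)[C@@H]1CB1C2CCCC1CCC2 | intermediate (not isolated)
20 | (12E)-15-nor-ent-labda-1,7,12-trien-14-ol | CC1=CC[C@@H]2C(C)(C)CC=C[C@@]2(C)[C@@H]1C/C=C(\C)CO | intermediate
21 | C2 catecholboronate and C14 catecholborate of 20 | CC1=CC[C@@H]2C(C)(C)C[C@@H](B3Oc4ccccc4O3)C[C@@]2(C)[C@@H]1C/C=C(\C)COB1Oc2ccccc2O1 | intermediate (not isolated)
22 | (12E)-15-nor-ent-labda-7,12-diene-2,14-diol, 2-OH anti to the C10 methyl | CC1=CC[C@@H]2C(C)(C)C[C@@H](O)C[C@@]2(C)[C@@H]1C/C=C(\C)CO | intermediate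
23 | (12R,13R)-12,13-epoxy-15-nor-ent-labd-7-ene-2,14-diol | CC1=CC[C@@H]2C(C)(C)C[C@@H](O)C[C@@]2(C)[C@@H]1C[C@H]3O[C@]3(C)CO | intermediate
24 | (13S)-15-nor-ent-labd-7-ene-2,13,14-triol | CC1=CC[C@@H]2C(C)(C)C[C@@H](O)C[C@@]2(C)[C@@H]1CC[C@](C)(O)CO | intermediate
25 | 14-O-tosylate of 24 | CC1=CC[C@@H]2C(C)(C)C[C@@H](O)C[C@@]2(C)[C@@H]1CC[C@](C)(O)COS(=O)(=O)c1ccc(C)cc1 | intermediate (not isolated)
26 | (13S)-13,14-epoxy-15-nor-ent-labd-7-en-2-ol | CC1=CC[C@@H]2C(C)(C)C[C@@H](O)C[C@@]2(C)[C@@H]1CC[C@@]3(C)CO3 | intermediate
27 | trimethylsulfonium iodide | C[S+](C)C.[I-] | starting material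
28 | (13S)-ent-labda-7,14-diene-2,13-diol | CC1=CC[C@@H]2C(C)(C)C[C@@H](O)C[C@@]2(C)[C@@H]1CC[C@](C)(O)C=C | intermediate
29 | 3-methylbut-2-enoic acid | CC(C)=CC(=O)O | starting material
30 | CNP0252389.1, (13S)-13-hydroxy-ent-labda-7,14-dien-2-yl 3-methylbut-2-enoate | CC1=CC[C@@H]2C(C)(C)C[C@@H](OC(=O)C=C(C)C)C[C@@]2(C)[C@@H]1CC[C@](C)(O)C=C | target

**Step count**
Total: 15 steps. Longest linear sequence: 14 steps (steps 1–7 and 9–15 from (S)-carvone); step 8 makes the coupling partner.

**Steps most likely to fail**

Step 10. Turnover at the ring A alkene, which sits next to the quaternary C10, may be slow. The rhodium hydride could then move the alkene, isomerise the allylic alcohol or deliver boron to C1. The fallback sets out from triene 14 and puts the C2 boron in before the side chain exists. Excess 9-BBN in THF at 65 °C should hydroborate both C9=C11 and C1=C2 to the bis-borane F1. In the Suzuki coupling with 18 (Pd(dppf)Cl2, AsPh3, Cs2CO3) only the primary C11–B bond transmetalates, which gives the C2 borane F2. Oxidation of the surviving secondary borane with NaOH/H2O2 returns to diol 22.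

Step 9. The β-branched alkylborane next to C10 may transmetalate slowly, so that protodeboronation or β-hydride elimination competes, and the one-pot format gives no chance to remove a minor C9 epimer. The fallback sets out from triene 14 and separates the two events. Borane 19 is oxidised (NaOH, H2O2) to ent-drima-1,7-dien-11-ol F3, which is purified. It is converted with I2, PPh3 and imidazole to the iodide F4, and zinc insertion (Zn, LiCl, THF) gives the alkylzinc iodide F5. Negishi coupling with 18 (pre-treated with i-PrMgCl; Pd(OAc)2 and a biarylphosphine) returns to 20.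

Step 4. The iron hydride may reduce the tertiary radical to an isopropyl group before ring closure, or transfer hydrogen to the vinyl ketone, and the enone may oligomerise. The fallback sets out from 8 and makes the same C4 radical from a carbon–bromine bond. HBr in AcOH adds to the isopropenyl group (Markovnikov) and to the vinyl ketone to give the dibromide F6. Et3N removes HBr only from the β-bromo ketone to give the tertiary bromide F7. Slow addition of Bu3SnH with AIBN in benzene at 80 °C closes ring A by the same 6-endo radical conjugate addition and returns to 9.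

**Further compounds**
F1 | step 10 | 2,11-bis(9-BBN) adduct of 14, boron at C2 anti to the C10 methyl | CC1=CC[C@@H]2C(C)(C)C[C@@H](B3C4CCCC3CCC4)C[C@@]2(C)[C@@H]1CB1C2CCCC1CCC2
F2 | step 10 | (12E)-2-(9-BBN-9-yl)-15-nor-ent-labda-7,12-dien-14-ol | CC1=CC[C@@H]2C(C)(C)C[C@@H](B3C4CCCC3CCC4)C[C@@]2(C)[C@@H]1C/C=C(\C)CO
F3 | step 9 | ent-drima-1,7-dien-11-ol | CC1=CC[C@@H]2C(C)(C)CC=C[C@@]2(C)[C@@H]1CO
F4 | step 9 | 11-iodo-ent-drima-1,7-diene | CC1=CC[C@@H]2C(C)(C)CC=C[C@@]2(C)[C@@H]1CI
F5 | step 9 | (ent-drima-1,7-dien-11-yl)zinc iodide | CC1=CC[C@@H]2C(C)(C)CC=C[C@@]2(C)[C@@H]1C[Zn]I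
F6 | step 4 | 6-(3-bromopropanoyl)-5-(2-bromopropan-2-yl)-2,6-dimethylcyclohex-2-en-1-one, arms trans | BrCCC(=O)[C@@]1(C)C(=O)C(C)=CC[C@@H]1C(C)(C)Br
F7 | step 4 | 6-acryloyl-5-(2-bromopropan-2-yl)-2,6-dimethylcyclohex-2-en-1-one, arms trans | C=CC(=O)[C@@]1(C)C(=O)C(C)=CC[C@@H]1C(C)(C)Br
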